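## Plan

Locants are those of benzofuran; ring A is the benzo ring, ring B the dihydrofuran, ring C the 2-aryl group.
Cuts, in retrosynthetic order: the MOM mask on the ring C phenol; the propenyl C=C at C5 (back to a C5 aldehyde and its methyl ester); C3–C3a together with O1–C7a of ring B; the oxirane oxygen; the C=C of a Z-propenylarene.
Feature that allows the double cut: O1 and C3 of ring B sit on the neighbouring ring A carbons C7a and C3a, C7a has the C7 methoxy group on its other side, and O1–C2–C3 is an opened 2-aryl-3-methyloxirane. An ortho-blocked aryl iodide and a cis-epoxide can therefore be merged by palladium/norbornene catalysis.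
Forward: rings A and C are bought as arenes; the ring C aldehyde is protected at its phenol, ethylidenated and epoxidised; ring B closes in step 4 (C3–C3a first, then O1–C7a); the C5 ester then becomes the E-propenyl group and the phenol is freed.
Stereochemistry: the Jacobsen epoxidation sets both carbons; C2 keeps its C–O bond to the end and C3 is inverted on epoxide opening, so the cis-(2R,3S)-epoxide maps onto the trans-(2S,3S) ring. The alkene geometries come from the Wittig (Z) and Julia–Kocienski (E) olefinations.

Key step: step 4

Assumption: 5-(ethylsulfonyl)-1-phenyl-1H-tetrazole is taken as a purchasable Julia–Kocienski reagent (otherwise two routine operations from 1-phenyl-1H-tetrazole-5-thiol: S-ethylation, then oxidation).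

## Route

Step 1
Reactants: 1 3-hydroxy-4,5-dimethoxybenzaldehyde
Product: 2 3-(methoxymethoxy)-4,5-dimethoxybenzaldehyde
Conditions: MOMCl, K2CO3, acetone, 0 °C to rt
Reagents that add atoms: chloromethyl methyl ether (MOMCl), COCCl
Why: Williamson-type O-alkylation of the phenoxide with the reactive α-chloro ether masks the only acidic, oxidisable OH as an acetal that is inert to ylide, hypochlorite, hot carbonate, hydride and amide base, and the aldehyde is left free for the next step.

Step 2
Reactants: 2 3-(methoxymethoxy)-4,5-dimethoxybenzaldehyde, 3 ethyltriphenylphosphonium bromide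
Product: 5 1,2-dimethoxy-3-(methoxymethoxy)-5-[(1Z)-prop-1-en-1-yl]benzene, via ethylidenetriphenylphosphorane 4 (not isolated)
Conditions: 3, KHMDS, THF, 0 °C; then 2, −78 °C to rt; AgNO3-impregnated silica if needed
Reagents that add atoms: none
Why: Wittig olefination with a non-stabilised ylide under lithium-free conditions runs under kinetic control through the cis-oxaphosphetane and should give mainly the Z-alkene, and residual E-isomer can be removed by argentation chromatography or left behind as the slow substrate of step 3.

Step 3
Reactants: 5 1,2-dimethoxy-3-(methoxymethoxy)-5-[(1Z)-prop-1-en-1-yl]benzene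
Product: 6 (2R,3S)-2-[3-(methoxymethoxy)-4,5-dimethoxyphenyl]-3-methyloxirane (cis)
Conditions: (R,R)-N,N'-bis(3,5-di-tert-butylsalicylidene)-1,2-cyclohexanediaminomanganese chloride (5 mol %), 4-phenylpyridine N-oxide (20 mol %), aq NaOCl (Na2HPO4 buffer, pH 11.3), CH2Cl2, 0 °C; Et3N-deactivated silica
Reagents that add atoms: sodium hypochlorite, [Na+].[O-]Cl
Why: Jacobsen–Katsuki epoxidation, in which the oxo species made from the trivalent manganese salen complex meets the Z-alkene side-on and the (R,R)-ligand directs oxygen to the face giving benzylic R and methyl-bearing S (the sense known for cis-β-methylstyrene-type alkenes), so that the catalyst sets both centres and the alkene geometry sets the cis relationship, while the N-oxide additive and low temperature curb the stepwise leak to trans-epoxide and the basic two-phase medium protects the acid-sensitive product.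

Step 4
Reactants: 6 (2R,3S)-2-[3-(methoxymethoxy)-4,5-dimethoxyphenyl]-3-methyloxirane (2 equiv), 7 methyl 4-iodo-3-methoxybenzoate
Product: 8 methyl (2S,3S)-7-methoxy-2-[3-(methoxymethoxy)-4,5-dimethoxyphenyl]-3-methyl-2,3-dihydro-1-benzofuran-5-carboxylate (trans)
Conditions: Pd(OAc)2 (10 mol %), XPhos (20 mol %), potassium 5-norbornene-2-carboxylate (1 equiv), K2CO3 (1.5 equiv), NMP, 80 °C, argon
Reagents that add atoms: none
Why: Proposed new method: zerovalent palladium (from Pd(OAc)2 and XPhos) inserts into the C7a–I bond of 7, the norbornene carboxylate inserts, and carboxylate-assisted palladation of the one free ortho C–H (C3a) gives the aryl–norbornyl palladacycle; this electron-rich divalent palladium centre attacks the potassium-coordinated epoxide from the rear at its methyl-bearing carbon, the resulting tetravalent palladium species reductively eliminates C3–C3a, and β-carbon elimination expels the norbornene. Ring B then closes as a five-membered ring by intramolecular C(sp2)–O reductive elimination at the ipso carbon C7a from a six-membered aryl palladium alkoxide chelate, a step helped by the para ester and by the bulky biaryl phosphine, which also disfavour β-hydride loss from C2. The closest known reaction type is the palladium/norbornene (Catellani) annulation of ortho-substituted aryl iodides with terminal epoxides to 2-substituted 2,3-dihydrobenzofurans, and a 1,2-disubstituted aryl epoxide lies outside that scope. C3 is the one centre made here: SN2-type opening inverts the methyl-bearing epoxide carbon, and because the C2–O bond is never broken the cis-epoxide is translated into the trans-(2S,3S) ring (C2 changes from R to S and C3 stays S only through changes in ligand ranking). The step needs a single ortho alkylation, which the C7 methoxy group secures by occupying the other ortho site and by supplying the ortho substituent that drives norbornene extrusion. It also needs attack at C–CH3 and not at the benzylic carbon, for which the substrate offers a small methyl group against a bulky 3,4,5-trioxygenated aryl group whose para methoxy group is twisted out of conjugation by its two neighbours, in a basic, Lewis-acid-free medium that gives benzylic ionisation no help.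

Step 5
Reactants: 8 methyl (2S,3S)-7-methoxy-2-[3-(methoxymethoxy)-4,5-dimethoxyphenyl]-3-methyl-2,3-dihydro-1-benzofuran-5-carboxylate
Product: 9 {(2S,3S)-7-methoxy-2-[3-(methoxymethoxy)-4,5-dimethoxyphenyl]-3-methyl-2,3-dihydro-1-benzofuran-5-yl}methanol
Conditions: LiAlH4, THF, 0 °C; aqueous work-up
Reagents that add atoms: none
Why: Standard LiAlH4 reduction of an aryl ester to the primary benzylic alcohol, with the acetal, the aryl ethers and ring B inert to hydride and no stereocentre involved.

Step 6
Reactants: 9 {(2S,3S)-7-methoxy-2-[3-(methoxymethoxy)-4,5-dimethoxyphenyl]-3-methyl-2,3-dihydro-1-benzofuran-5-yl}methanol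
Product: 10 (2S,3S)-7-methoxy-2-[3-(methoxymethoxy)-4,5-dimethoxyphenyl]-3-methyl-2,3-dihydro-1-benzofuran-5-carbaldehyde
Conditions: activated MnO2 (excess), CH2Cl2, rt
Reagents that add atoms: none
Why: Heterogeneous MnO2 oxidation of an electron-rich benzylic alcohol stops at the aldehyde under neutral conditions that leave the MOM ether and C2/C3 untouched.

Step 7
Reactants: 10 (2S,3S)-7-methoxy-2-[3-(methoxymethoxy)-4,5-dimethoxyphenyl]-3-methyl-2,3-dihydro-1-benzofuran-5-carbaldehyde, 11 5-(ethylsulfonyl)-1-phenyl-1H-tetrazole
Product: 13 (2S,3S)-7-methoxy-2-[3-(methoxymethoxy)-4,5-dimethoxyphenyl]-3-methyl-5-[(1E)-prop-1-en-1-yl]-2,3-dihydro-1-benzofuran, via metalated sulfone 12 (not isolated)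
Conditions: 11, KHMDS, DME, −60 °C; then 10, −60 °C to rt
Reagents that add atoms: none
Why: Julia–Kocienski olefination, in which addition of the potassium sulfonyl carbanion to the non-enolisable aryl aldehyde, Smiles rearrangement and antiperiplanar loss of SO2 and tetrazololate should give the conjugated E-alkene, while C2–H and C3–H are not acidified (C3a is meta to the formyl group) and so are not epimerised.

Step 8
Reactants: 13 (2S,3S)-7-methoxy-2-[3-(methoxymethoxy)-4,5-dimethoxyphenyl]-3-methyl-5-[(1E)-prop-1-en-1-yl]-2,3-dihydro-1-benzofuran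
Product: 14 5-{(2S,3S)-7-methoxy-3-methyl-5-[(1E)-prop-1-en-1-yl]-2,3-dihydro-1-benzofuran-2-yl}-2,3-dimethoxyphenol (CNP0299956.1)
Conditions: HCl (cat.), MeOH, 40 °C
Reagents that add atoms: none
Why: Acid-catalysed acetal exchange with methanol should cleave the aryl MOM ether much faster than the propenylarene is protonated, and should the C2–O1 bond ionise reversibly, reclosure under the control of the fixed C3 centre returns the more stable trans ring.

## Compound list

1 | 3-hydroxy-4,5-dimethoxybenzaldehyde | O=Cc1cc(O)c(OC)c(OC)c1 | starting material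
2 | 3-(methoxymethoxy)-4,5-dimethoxybenzaldehyde | O=Cc1cc(OCOC)c(OC)c(OC)c1 | intermediate
3 | ethyltriphenylphosphonium bromide | CC[P+](c1ccccc1)(c1ccccc1)c1ccccc1.[Br-] | starting material
4 | ethylidenetriphenylphosphorane (not isolated) | CC=P(c1ccccc1)(c1ccccc1)c1ccccc1 | intermediate
5 | 1,2-dimethoxy-3-(methoxymethoxy)-5-[(1Z)-prop-1-en-1-yl]benzene | C/C=C\c1cc(OCOC)c(OC)c(OC)c1 | intermediate
6 | (2R,3S)-2-[3-(methoxymethoxy)-4,5-dimethoxyphenyl]-3-methyloxirane (cis) | C[C@H]1[C@@H](c2cc(OCOC)c(OC)c(OC)c2)O1 | intermediate
7 | methyl 4-iodo-3-methoxybenzoate | COC(=O)c1ccc(I)c(OC)c1 | starting material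
8 | methyl (2S,3S)-7-methoxy-2-[3-(methoxymethoxy)-4,5-dimethoxyphenyl]-3-methyl-2,3-dihydro-1-benzofuran-5-carboxylate | COC(=O)c1cc(OC)c2c(c1)[C@H](C)[C@@H](c1cc(OCOC)c(OC)c(OC)c1)O2 | intermediate
9 | {(2S,3S)-7-methoxy-2-[3-(methoxymethoxy)-4,5-dimethoxyphenyl]-3-methyl-2,3-dihydro-1-benzofuran-5-yl}methanol | OCc1cc(OC)c2c(c1)[C@H](C)[C@@H](c1cc(OCOC)c(OC)c(OC)c1)O2 | intermediate
10 | (2S,3S)-7-methoxy-2-[3-(methoxymethoxy)-4,5-dimethoxyphenyl]-3-methyl-2,3-dihydro-1-benzofuran-5-carbaldehyde | O=Cc1cc(OC)c2c(c1)[C@H](C)[C@@H](c1cc(OCOC)c(OC)c(OC)c1)O2 | intermediate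
11 | 5-(ethylsulfonyl)-1-phenyl-1H-tetrazole | CCS(=O)(=O)c1nnnn1-c1ccccc1 | starting material
12 | potassium 1-[(1-phenyl-1H-tetrazol-5-yl)sulfonyl]ethan-1-ide (not isolated) | C[CH-]S(=O)(=O)c1nnnn1-c1ccccc1.[K+] | intermediate
13 | (2S,3S)-7-methoxy-2-[3-(methoxymethoxy)-4,5-dimethoxyphenyl]-3-methyl-5-[(1E)-prop-1-en-1-yl]-2,3-dihydro-1-benzofuran | C/C=C/c1cc(OC)c2c(c1)[C@H](C)[C@@H](c1cc(OCOC)c(OC)c(OC)c1)O2 | intermediate
14 | 5-{(2S,3S)-7-methoxy-3-methyl-5-[(1E)-prop-1-en-1-yl]-2,3-dihydro-1-benzofuran-2-yl}-2,3-dimethoxyphenol | C/C=C/c1cc(OC)c2c(c1)[C@H](C)[C@@H](c1cc(O)c(OC)c(OC)c1)O2 | target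

## Step count and risks

Total step count: 8. Longest linear sequence: 8 steps (1 to 14).

**Step 4 (new method).**
- The palladacycle may fail to engage a 1,2-disubstituted epoxide, or may open it at the benzylic carbon.
- Iodide released during turnover may open the epoxide first and erode the clean inversion.
- Zerovalent palladium may isomerise the epoxide faster than it is consumed.

The fallback uses known chemistry only, sets out from 2 and returns at 8.
- EtMgBr adds to 2 to give racemic 1-[3-(methoxymethoxy)-4,5-dimethoxyphenyl]propan-1-ol F1, and MnO2 oxidises it to 1-[3-(methoxymethoxy)-4,5-dimethoxyphenyl]propan-1-one F2.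
- In parallel, commercial methyl 4-amino-3-methoxybenzoate is brominated ortho to nitrogen (NBS, MeCN) to methyl 4-amino-3-bromo-5-methoxybenzoate F3. Sandmeyer chlorination (t-BuONO, CuCl2, MeCN) then gives methyl 3-bromo-4-chloro-5-methoxybenzoate F4.
- Palladium-catalysed ketone α-arylation of F2 at the C–Br bond of F4 (Pd2(dba)3, Xantphos, K3PO4, toluene, 90 °C) forms C3–C3a in racemic methyl 4-chloro-3-methoxy-5-{1-[3-(methoxymethoxy)-4,5-dimethoxyphenyl]-1-oxopropan-2-yl}benzoate F5.
- Noyori–Ikariya transfer hydrogenation with dynamic kinetic resolution (RuCl[(S,S)-TsDPEN](p-cymene), HCO2H/Et3N) equilibrates the acidic C3–H. It reduces one ketone enantiomer in the Felkin–Anh sense to methyl 4-chloro-3-{(1S,2S)-1-hydroxy-1-[3-(methoxymethoxy)-4,5-dimethoxyphenyl]propan-2-yl}-5-methoxybenzoate F6, which sets both centres.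
- Palladium-catalysed intramolecular aryl etherification at the C–Cl bond (Pd(OAc)2, 2-(di-tert-butylphosphino)-1,1'-binaphthyl, Cs2CO3, toluene, 80 °C) closes O1–C7a with retention at C2 and gives 8.

**Step 3.**
- The radical-type intermediate of manganese-oxo transfer may rotate before ring closure, which leaks to the trans series.
- Facial selectivity may drop with the trioxygenated arene.
- Hypochlorite may chlorinate ring C.
- The epoxide may ring-open during isolation.

The fallback sets out from 5 and returns at 6. It replaces the stepwise metal-oxo transfer by a concerted organocatalytic dioxirane transfer: a Shi-type epoxidation with the D-glucose-derived oxazolidinone-fused ketone developed for cis-alkenes. Conditions are KHSO5 (as its triple salt with KHSO4 and K2SO4), K2CO3 buffer and DME/water at −10 to 0 °C. The spiro transition state allows no C–C rotation, so the cis geometry is kept, and no chlorinating oxidant is present. The enantiomeric series of the ketone is chosen to deliver the (2R,3S)-epoxide, as expected by analogy with cis-β-methylstyrene. No new compound arises on this path (F0).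

**Step 2.**
- Reversible oxaphosphetane formation (stereochemical drift), common with aromatic aldehydes, may erode the Z-selectivity.
- Any E-alkene that is epoxidised ends as the wrong ring B diastereomer.

The fallback sets out from 2 and returns at 5.
- Corey–Fuchs homologation (CBr4, PPh3, CH2Cl2, 0 °C) gives 5-(2,2-dibromoethenyl)-1,2-dimethoxy-3-(methoxymethoxy)benzene F7.
- n-BuLi (2 equiv, THF, −78 °C) followed by MeI gives 1,2-dimethoxy-3-(methoxymethoxy)-5-(prop-1-yn-1-yl)benzene F8.
- Semihydrogenation over Pd/CaCO3 poisoned with Pb(OAc)2 (Lindlar catalyst; quinoline, H2, EtOAc) delivers both hydrogens to one face of the alkyne, so the Z geometry of 5 is fixed by the mechanism.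

## Further compounds

F1 | step 4 | 1-[3-(methoxymethoxy)-4,5-dimethoxyphenyl]propan-1-ol (racemic) | CCC(O)c1cc(OCOC)c(OC)c(OC)c1
F2 | step 4 | 1-[3-(methoxymethoxy)-4,5-dimethoxyphenyl]propan-1-one | CCC(=O)c1cc(OCOC)c(OC)c(OC)c1
F3 | step 4 | methyl 4-amino-3-bromo-5-methoxybenzoate | COC(=O)c1cc(Br)c(N)c(OC)c1
F4 | step 4 | methyl 3-bromo-4-chloro-5-methoxybenzoate | COC(=O)c1cc(Br)c(Cl)c(OC)c1
F5 | step 4 | methyl 4-chloro-3-methoxy-5-{1-[3-(methoxymethoxy)-4,5-dimethoxyphenyl]-1-oxopropan-2-yl}benzoate (racemic) | COC(=O)c1cc(OC)c(Cl)c(c1)C(C)C(=O)c1cc(OCOC)c(OC)c(OC)c1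
F6 | step 4 | methyl 4-chloro-3-{(1S,2S)-1-hydroxy-1-[3-(methoxymethoxy)-4,5-dimethoxyphenyl]propan-2-yl}-5-methoxybenzoate | COC(=O)c1cc(OC)c(Cl)c(c1)[C@H](C)[C@@H](c1cc(OCOC)c(OC)c(OC)c1)O
F0 | step 3 | none | none
F7 | step 2 | 5-(2,2-dibromoethenyl)-1,2-dimethoxy-3-(methoxymethoxy)benzene | BrC(Br)=Cc1cc(OCOC)c(OC)c(OC)c1
F8 | step 2 | 1,2-dimethoxy-3-(methoxymethoxy)-5-(prop-1-yn-1-yl)benzene | CC#Cc1cc(OCOC)c(OC)c(OC)c1
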